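## Structural features

The target 29 is a 2-hydroxychroman-4-one. Ring A is hexasubstituted (C5–OH, C6–OMe, C7–OH, C8–Me, C8a–O1, C4a–C4) and is fused to the dihydropyranone ring C, which carries a lactol at C2 and a hydroxy(4-hydroxyphenyl)methyl group (C9) at C3. Three stereocentres stand in a row: C2 (S), C3 (R) and C9 (S). C2 and C3 are trans on ring C, and C3 and C9 are syn along the chain C4–C3–C9–aryl. C2 is anomeric and C3 lies between the C4 ketone and the masked C2 aldehyde, so only C9 is configurationally firm. The molecule is fragile: the lactol can lose water to a chromone, the C9 alcohol is both a β-hydroxy ketone and a para-hydroxybenzylic alcohol that ionises in acid, and the oxygen-rich ring A is easily oxidised. The real difficulties are to tell O1, O5/O7 and the C6 methyl ether apart on a ring with no free position, and to fix C3 relative to C9 and carry it to a product that tolerates neither acid, strong base nor heat. C4, C3 and C2 are a β-keto aldehyde in disguise. A 5-alkoxy-2-isoxazoline holds these three carbons at the right oxidation levels (C4 as C=N, C2 as a mixed acetal), so the ring A nitrile oxide carbon can become C4 and add to C3 of an enol ether whose allylic carbon is C9.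

## Logic of the disconnections

29 ⇒ 28 ⇒ 27. The C9 O–Si bond and the three O–benzyl bonds are cut last, because 29 tolerates nothing harsher than buffered fluoride and hydrogen. Hydrogenolysis is placed before desilylation so that the benzylic C9–O bond meets the catalyst only as a silyl ether. The demand is a neutral final step.

27 ⇒ 25. The lactol bond C2–O1 is opened and the C4 ketone is traced back to the C=N of an isoxazoline whose C5 acetal is C2. O1 is already a free phenol in 25, so the aldehyde released at C2 is trapped at once and never sits free beside an imine. The demand is N–O scission in a neutral medium, with imine hydrolysis faster than tautomerisation to the enamine that would erase C3.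

25 ⇒ 24. The O1–Si bond is cut. O1 must be masked on the dipole but freed without acid, because 24 holds a 5-methoxyisoxazoline (which aromatises by loss of methanol) and an ionisable benzylic silyl ether. An acetal at O1 would call for acid exactly here, so an aryl silyl ether is used; buffered fluoride removes it in the presence of the alkyl silyl ether.

24 ⇒ 15 + 23 (key step). The bonds C3–C4 and O–C2 are cut together. This splits the molecule into the complete ring A and the complete C2–C3–C9–aryl unit, and creates C3 under the control of C9. The demand is a dipole stable enough to be warmed with a hindered 1,2-disubstituted enol ether, an E double bond, and an acid-free medium.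

15 ⇒ 13 ⇒ 12 ⇒ 11. The C≡N–O group comes from CH=O through the oxime, and the O1 silyl ether from the free ortho-phenol of 11. The demand is that oxime chlorination does not touch the ring, which is met because the ring has no free position.

11 ⇒ 8. The C4a–CHO bond is cut. The acetal on O1 in 8 directs lithiation to the only ring C–H and is then lost in the acidic work-up, so no separate deprotection is needed.

8 ⇒ 5 ⇒ 4 ⇒ 3 ⇒ 1. The C6–O bond is traced to a formyl group (Dakin logic), and that formyl group to the symmetrical triol 1. In 3 the hydroxyl para to the aldehyde is the only one not chelated, which differentiates O1 from O5 and O7 without extra steps.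

23 ⇒ 22 ⇒ 20. The enol C2–O bond and then the C–I bond are cut, back to a terminal alkyne. Syn hydrometalation fixes the E geometry without an olefination that would give mixtures.

20 ⇒ 19 ⇒ 16 + 17. The C9–C3 bond is cut, and C9 is set by catalytic asymmetric alkynylation of an aryl aldehyde. A chiral-pool entry through an electron-rich arylglycine would pass through a diazotisation and an α-aryl-α-silyloxy aldehyde, both of which endanger the configuration at C9, so it is not used.

## Other disconnections considered

Alternative 1: The cut lies inside ring A at C4a–C8a; the six ring carbons are traced to a squaric ester (C8a, C8, C7, C6) and a 1-alkoxyvinyl unit (C5, C4a). In the forward sense cyclobutenone A2 would be heated. Conrotatory 4π opening should give a dienylketene, 6π electrocyclisation should form C4a–C8a, and tautomerisation should give phenol A1.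
- In favour: every ring A substituent is placed by the order of nucleophile additions to the squarate, O1 emerges as the only free hydroxyl and the C6 oxygen is already methylated. On the differentiation of O1 this plan is the better one, since the chosen route needs a selective mono-protection and a protecting-group exchange.
- Against: A1 is only an aromatic building block. None of C2, C3 and C9 and neither C3–C4 nor O–C2 is addressed, so a step like step 13 would still be needed. The isopropyl ethers at O5 and O7 need a boron trihalide for removal, which 29 would not survive, so they would have to be exchanged early.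
- Comparison: ring synthesis against substitution of a preformed arene; two pericyclic steps against formylation, Dakin oxidation and lithiation. About four operations to A1 equal the four steps to 8, but the ether exchange adds two or three, so it is not shorter overall.

Alternative 2: C8a–O1 and C4–C4a are cut at once, giving the ring A aryne (from A5) and the acid A4, which carries C2 as a dioxolane and both C3 and C9. In the forward sense CsF would release the aryne. The carboxylate oxygen should add at C8a (remote from the C5 benzyloxy group), the aryl anion at C4a should attack the acyl carbon, and the four-membered intermediate should open to the phenoxide of A3.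
- In favour: it is highly convergent. O1 is set free in the key step, so no O1 protecting group is needed, which is better than the chosen plan. The syn C3/C9 pair could be made beforehand by an auxiliary-controlled syn aldol, a more predictable source of C3 than the substrate-controlled facial selectivity of step 13, and this is also named as better.
- Against: insertion competes with plain O-arylation, especially with an α-branched acid. A3 has an acidic C3–H between ketone and acetal and β to a silyloxy group, in a medium containing fluoride, so epimerisation and β-elimination threaten. A5 is a hexasubstituted silyl triflate with a long preparation. The dioxolane must be hydrolysed by acid at the end, the condition that C9 and the lactol tolerate least.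
- Comparison: both plans join ring A to a three-carbon unit through two bonds, but here no stereocentre is created in the key step against two in step 13. The mechanism is stepwise polar against concerted. The endgame is one step shorter on paper but finishes in acid, so there is no net gain.

Alternative 3: C2–C3 is cut. C2 is traced to a formate on O1, and formate and ketone both to oxidative cleavage of the C2=C3 bond of benzofuran A8. In the forward sense LiN(SiMe3)2 would deprotonate keto formate A7 at C3. The enolate should add to the formate carbonyl through a six-membered array, and the tetrahedral lithium alkoxide is the lactolate of A6, which is identical with 27.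
- In favour: it converges on the same intermediate, so the endgame is shared. Ring C is formed directly at the final oxidation level with no imine stage, so the enamine channel that threatens C3 in step 15 is absent. On this point, and by one step after the key step, it is the better plan.
- Against: an enolate with a β-silyloxy group at C9 can eliminate to a chalcone-type enone. C3 arises by acyclic 1,2-induction in an ionic addition with no reliable model, and collapse of the lactolate to phenoxide and β-keto aldehyde enolate would erase it. Oxidative cleavage of a benzofuran beside an oxygen-rich arene and benzyl ethers raises chemoselectivity problems.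
- Comparison: one C–C bond and ring C directly, against two bonds and a temporary heterocycle. The plans are equal in stereocentres formed. Polar acyl transfer stands against a cycloaddition with a recognised stereochemical model. Step economy is about equal.

Key step: step 13

Assumption: C2 is a hemiacetal centre that equilibrates through the hydroxy aldehyde, and the 2,3-trans lactol of 29 is taken to be the anomer favoured at equilibrium, so no step is devoted to C2.

## Route

Step 1
Reactants: 1 2,4,6-trihydroxytoluene
Product: 3 2,4,6-trihydroxy-3-methylbenzaldehyde, via iminium chloride 2 (not isolated)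
Conditions: POCl3, DMF, EtOAc, 0 °C → rt; then H2O, 50 °C
Reagents that add atoms: N,N-dimethylformamide, CN(C)C=O; water, O
Why: Vilsmeier–Haack formylation of a phloroglucinol; the two free ring positions are equivalent and the precipitating iminium salt should stop the reaction after one formylation, water then supplying the carbonyl oxygen.

Step 2
Reactants: 3 2,4,6-trihydroxy-3-methylbenzaldehyde
Product: 4 2,6-dihydroxy-4-(methoxymethoxy)-3-methylbenzaldehyde
Conditions: MOMCl (1.05 equiv), iPr2NEt, THF, 0 °C
Reagents that add atoms: chloromethyl methyl ether, COCCl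
Why: Williamson-type O-alkylation; the hydroxyl para to the aldehyde is the most acidic and the only one not held in a hydrogen bond to C=O, so one equivalent should react there.

Step 3
Reactants: 4 2,6-dihydroxy-4-(methoxymethoxy)-3-methylbenzaldehyde
Product: 5 2,6-bis(benzyloxy)-4-(methoxymethoxy)-3-methylbenzaldehyde
Conditions: BnBr, K2CO3, DMF, 60 °C
Reagents that add atoms: benzyl bromide, BrCc1ccccc1
Why: Williamson etherification of the two chelated phenols under forcing conditions; the dipolar aprotic solvent favours O- over C-benzylation.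

Step 4
Reactants: 5 2,6-bis(benzyloxy)-4-(methoxymethoxy)-3-methylbenzaldehyde
Product: 8 1,3-bis(benzyloxy)-2-methoxy-5-(methoxymethoxy)-4-methylbenzene, via aryl formate 6 (not isolated), via phenol 7 (not isolated)
Conditions: mCPBA, CH2Cl2, 0 °C → rt; aq NaHCO3 wash; K2CO3, MeOH, 0 °C; then MeI, K2CO3, DMF, rt
Reagents that add atoms: 3-chloroperoxybenzoic acid, OOC(=O)c1cccc(Cl)c1; iodomethane, CI
Why: Dakin-type Baeyer–Villiger oxidation, in which the electron-rich 2,6-dialkoxyaryl group migrates in preference to hydrogen; the formate is methanolysed and the air-sensitive para-alkoxyphenol is methylated at once (Williamson).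

Step 5
Reactants: 8 1,3-bis(benzyloxy)-2-methoxy-5-(methoxymethoxy)-4-methylbenzene
Product: 11 2,4-bis(benzyloxy)-6-hydroxy-3-methoxy-5-methylbenzaldehyde, via aryllithium 9 (not isolated), via MOM aldehyde 10 (not isolated)
Conditions: n-BuLi, THF, −20 → 0 °C; DMF, −78 °C → rt; then 3 M HCl, THF, 50 °C
Reagents that add atoms: N,N-dimethylformamide, CN(C)C=O
Why: Directed ortho-lithiation at the only ring C–H, flanked by the acetal and a benzyloxy oxygen, followed by formylation; the acid quench should also cleave the acetal ortho to the new carbonyl, while benzyl ethers are stable to aqueous HCl.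

Step 6
Reactants: 11 2,4-bis(benzyloxy)-6-hydroxy-3-methoxy-5-methylbenzaldehyde
Product: 12 2,4-bis(benzyloxy)-6-[(tert-butyldimethylsilyl)oxy]-3-methoxy-5-methylbenzaldehyde
Conditions: TBSOTf, 2,6-lutidine, CH2Cl2, 0 °C
Reagents that add atoms: tert-butyldimethylsilyl trifluoromethanesulfonate, CC(C)(C)[Si](C)(C)OS(=O)(=O)C(F)(F)F
Why: O-silylation of a chelated, hindered phenol needs the silyl triflate; the silyl ether is chosen for O1 because buffered fluoride removes it later without acid.

Step 7
Reactants: 12 2,4-bis(benzyloxy)-6-[(tert-butyldimethylsilyl)oxy]-3-methoxy-5-methylbenzaldehyde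
Product: 13 (E)-2,4-bis(benzyloxy)-6-[(tert-butyldimethylsilyl)oxy]-3-methoxy-5-methylbenzaldehyde oxime
Conditions: NH2OH·HCl, NaOAc, EtOH/THF, rt
Reagents that add atoms: hydroxylamine hydrochloride, Cl.NO
Why: Oxime condensation in an acetate buffer, which should leave the aryl silyl ether intact; the E aldoxime is expected.

Step 8
Reactants: 13 (E)-2,4-bis(benzyloxy)-6-[(tert-butyldimethylsilyl)oxy]-3-methoxy-5-methylbenzaldehyde oxime
Product: 15 2,4-bis(benzyloxy)-6-[(tert-butyldimethylsilyl)oxy]-3-methoxy-5-methylbenzonitrile oxide, via hydroximoyl chloride 14 (not isolated)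
Conditions: NCS, DMF, rt; then Et3N, CH2Cl2, 0 °C; cold aqueous wash
Reagents that add atoms: none
Why: Oxime chlorination followed by 1,3-dehydrochlorination; the ring has no free position for chlorination, and the two ortho oxygen substituents block dimerisation to the furoxan, so the dipole should be isolable.

Step 9
Reactants: 16 4-(benzyloxy)benzaldehyde; 17 ethynyltrimethylsilane
Product: 19 (S)-1-[4-(benzyloxy)phenyl]prop-2-yn-1-ol, via silylalkynol 18 (not isolated)
Conditions: Me2Zn, ProPhenol ligand (10 mol %, the antipode that gives Si-face addition), toluene, 0 °C → rt; aq NH4Cl; then K2CO3, MeOH, rt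
Reagents that add atoms: none
Why: Catalytic asymmetric alkynylzinc addition to an aryl aldehyde; delivery of the alkynyl group to the Si face sets C9, and methanolysis removes the C-silyl group (18 is named R and 19 S only because the silylalkynyl group outranks aryl in the priority rules).

Step 10
Reactants: 19 (S)-1-[4-(benzyloxy)phenyl]prop-2-yn-1-ol
Product: 20 tert-butyl({(1S)-1-[4-(benzyloxy)phenyl]prop-2-yn-1-yl}oxy)dimethylsilane
Conditions: TBSCl, imidazole, DMF, rt
Reagents that add atoms: tert-butyldimethylsilyl chloride, CC(C)(C)[Si](C)(C)Cl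
Why: Silylation under basic conditions, so the ionisable benzylic carbinol never meets acid.

Step 11
Reactants: 20 tert-butyl({(1S)-1-[4-(benzyloxy)phenyl]prop-2-yn-1-yl}oxy)dimethylsilane
Product: 22 tert-butyl({(1S,2E)-1-[4-(benzyloxy)phenyl]-3-iodoprop-2-en-1-yl}oxy)dimethylsilane, via alkenylzirconocene 21 (not isolated)
Conditions: Cp2Zr(H)Cl, THF, rt, dark; then I2, THF, 0 °C
Reagents that add atoms: iodine, II
Why: Hydrozirconation adds Zr–H syn with zirconium on the terminal carbon, and iodinolysis proceeds with retention, so only the E vinyl iodide should form.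

Step 12
Reactants: 22 tert-butyl({(1S,2E)-1-[4-(benzyloxy)phenyl]-3-iodoprop-2-en-1-yl}oxy)dimethylsilane
Product: 23 tert-butyl({(1S,2E)-1-[4-(benzyloxy)phenyl]-3-methoxyprop-2-en-1-yl}oxy)dimethylsilane
Conditions: CuI (copper monoiodide, 10 mol %), 3,4,7,8-tetramethyl-1,10-phenanthroline (20 mol %), Cs2CO3, MeOH (5 equiv), toluene, 80 °C, sealed tube
Reagents that add atoms: methanol, CO
Why: Ullmann-type copper-catalysed C–O coupling of a vinyl iodide with an alcohol, which keeps the double-bond geometry; the basic medium suits both the enol ether and the silyl ether.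

Step 13
Reactants: 15 2,4-bis(benzyloxy)-6-[(tert-butyldimethylsilyl)oxy]-3-methoxy-5-methylbenzonitrile oxide; 23 tert-butyl({(1S,2E)-1-[4-(benzyloxy)phenyl]-3-methoxyprop-2-en-1-yl}oxy)dimethylsilane
Product: 24 (4R,5S)-3-{2,4-bis(benzyloxy)-6-[(tert-butyldimethylsilyl)oxy]-3-methoxy-5-methylphenyl}-4-{(S)-[4-(benzyloxy)phenyl][(tert-butyldimethylsilyl)oxy]methyl}-5-methoxy-4,5-dihydro-1,2-oxazole
Conditions: 15 (1.5 equiv), toluene (0.5 M), powdered K2CO3, 70 °C, 48 h, Ar, dark
Reagents that add atoms: none
Why: Concerted, asynchronous [3+2] (1,3-dipolar) cycloaddition, suprafacial on both partners, of the kind known for nitrile oxides with vinyl ethers (5-alkoxy-2-isoxazolines) and with chiral allylic ethers. The leading interaction is HOMO(enol ether)–LUMO(dipole): C3, the enol ether carbon with the larger HOMO coefficient, bonds to the dipole carbon (future C4) and the alkoxy-bearing C2 bonds to the dipole oxygen, so the regiochemistry follows the polarisation of the enol ether. The isoxazoline ring is closed by intermolecular annulation, both σ-bonds (C3–C4 and O–C2) forming in the same step, so no exo/endo cyclisation mode applies. Isoxazoline C5 (C2) is tied to C4 (C3) by the E geometry of 23, which can only give the 4,5-trans ring. Isoxazoline C4 (C3) is controlled by C9: in the preferred transition state the C9–O bond lies inside, near the plane of the C=C bond, the aryl group stands anti to the incoming dipole and the hydrogen points outside towards the bulky dipole aryl group, which exposes the face leading to 4R. The E geometry is essential, because a Z enol ether would suffer allylic 1,3-strain with an inside oxygen and turn the other face. The step needs regioselectivity, facial selectivity and chemoselectivity against dimerisation or isocyanate formation: the enol ether oxygen secures the first, the silyloxy/aryl pair at C9 the second, and the two ortho oxygen substituents of 15 the third, while the solid base keeps the enol ether and the new acetal free of acid.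

Step 14
Reactants: 24 (4R,5S)-3-{2,4-bis(benzyloxy)-6-[(tert-butyldimethylsilyl)oxy]-3-methoxy-5-methylphenyl}-4-{(S)-[4-(benzyloxy)phenyl][(tert-butyldimethylsilyl)oxy]methyl}-5-methoxy-4,5-dihydro-1,2-oxazole
Product: 25 3,5-bis(benzyloxy)-2-[(4R,5S)-4-{(S)-[4-(benzyloxy)phenyl][(tert-butyldimethylsilyl)oxy]methyl}-5-methoxy-4,5-dihydro-1,2-oxazol-3-yl]-4-methoxy-6-methylphenol
Conditions: TBAF (1.1 equiv), AcOH (1.1 equiv), THF, 0 °C
Reagents that add atoms: none
Why: Fluoride cleaves an aryl O–Si bond far faster than a secondary alkyl O–Si bond because phenoxide is the better leaving group; the acetic acid buffer keeps the medium neutral so that methanol is not eliminated across C4–C5 of the isoxazoline.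

Step 15
Reactants: 25 3,5-bis(benzyloxy)-2-[(4R,5S)-4-{(S)-[4-(benzyloxy)phenyl][(tert-butyldimethylsilyl)oxy]methyl}-5-methoxy-4,5-dihydro-1,2-oxazol-3-yl]-4-methoxy-6-methylphenol
Product: 27 (2S,3R)-5,7-bis(benzyloxy)-3-{(S)-[4-(benzyloxy)phenyl][(tert-butyldimethylsilyl)oxy]methyl}-2-hydroxy-6-methoxy-8-methylchroman-4-one, via imino hemiacetal 26 (not isolated)
Conditions: Mo(CO)6 (1.2 equiv), MeCN/H2O (10:1), 80 °C
Reagents that add atoms: water, O
Why: Reductive N–O cleavage by zerovalent molybdenum, a standard opening of 3-aryl-2-isoxazolines; the N–H imine is hydrolysed to the C4 ketone, the hemiacetal at C2 loses methanol, and the aldehyde is captured by the neighbouring phenol O1 (6-exo-trig hemiacetalisation), C2 settling as the more stable anomer.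

Step 16
Reactants: 27 (2S,3R)-5,7-bis(benzyloxy)-3-{(S)-[4-(benzyloxy)phenyl][(tert-butyldimethylsilyl)oxy]methyl}-2-hydroxy-6-methoxy-8-methylchroman-4-one
Product: 28 (2S,3R)-3-{(S)-[(tert-butyldimethylsilyl)oxy](4-hydroxyphenyl)methyl}-2,5,7-trihydroxy-6-methoxy-8-methylchroman-4-one
Conditions: H2 (1 atm), Pd/C, EtOAc/THF, rt
Reagents that add atoms: none
Why: Hydrogenolysis of the three aryl benzyl ethers in a neutral solvent; the benzylic silyl ether at C9 and the hydrogen-bonded aryl ketone should be inert at this pressure.

Step 17
Reactants: 28 (2S,3R)-3-{(S)-[(tert-butyldimethylsilyl)oxy](4-hydroxyphenyl)methyl}-2,5,7-trihydroxy-6-methoxy-8-methylchroman-4-one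
Product: 29 (2S,3R)-2,5,7-trihydroxy-3-[(S)-hydroxy(4-hydroxyphenyl)methyl]-6-methoxy-8-methylchroman-4-one
Conditions: HF·pyridine, pyridine, THF, 0 °C → rt; quench with Me3SiOMe, evaporate
Reagents that add atoms: none
Why: Buffered fluoride desilylation, which forms no free alkoxide (no retro-aldol) and is only weakly acidic (no ionisation at C9); the quench leaves only volatile by-products.

## Compound list

1 | 2,4,6-trihydroxytoluene | Cc1c(O)cc(O)cc1O | starting material
2 | N-methyl-N-[(2,4,6-trihydroxy-3-methylphenyl)methylidene]methanaminium chloride | C[N+](C)=Cc1c(O)c(C)c(O)cc1O.[Cl-] | intermediate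
3 | 2,4,6-trihydroxy-3-methylbenzaldehyde | O=Cc1c(O)c(C)c(O)cc1O | intermediate
4 | 2,6-dihydroxy-4-(methoxymethoxy)-3-methylbenzaldehyde | O=Cc1c(O)c(C)c(OCOC)cc1O | intermediate
5 | 2,6-bis(benzyloxy)-4-(methoxymethoxy)-3-methylbenzaldehyde | O=Cc1c(OCc2ccccc2)c(C)c(OCOC)cc1OCc1ccccc1 | intermediate
6 | 2,6-bis(benzyloxy)-4-(methoxymethoxy)-3-methylphenyl formate | O=COc1c(OCc2ccccc2)c(C)c(OCOC)cc1OCc1ccccc1 | intermediate
7 | 2,6-bis(benzyloxy)-4-(methoxymethoxy)-3-methylphenol | Oc1c(OCc2ccccc2)c(C)c(OCOC)cc1OCc1ccccc1 | intermediate
8 | 1,3-bis(benzyloxy)-2-methoxy-5-(methoxymethoxy)-4-methylbenzene | COc1c(OCc2ccccc2)c(C)c(OCOC)cc1OCc1ccccc1 | intermediate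
9 | [2,4-bis(benzyloxy)-3-methoxy-6-(methoxymethoxy)-5-methylphenyl]lithium | COc1c(OCc2ccccc2)c(C)c(OCOC)c([Li])c1OCc1ccccc1 | intermediate
10 | 2,4-bis(benzyloxy)-3-methoxy-6-(methoxymethoxy)-5-methylbenzaldehyde | COc1c(OCc2ccccc2)c(C)c(OCOC)c(C=O)c1OCc1ccccc1 | intermediate
11 | 2,4-bis(benzyloxy)-6-hydroxy-3-methoxy-5-methylbenzaldehyde | COc1c(OCc2ccccc2)c(C)c(O)c(C=O)c1OCc1ccccc1 | intermediate
12 | 2,4-bis(benzyloxy)-6-[(tert-butyldimethylsilyl)oxy]-3-methoxy-5-methylbenzaldehyde | COc1c(OCc2ccccc2)c(C)c(O[Si](C)(C)C(C)(C)C)c(C=O)c1OCc1ccccc1 | intermediate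
13 | (E)-2,4-bis(benzyloxy)-6-[(tert-butyldimethylsilyl)oxy]-3-methoxy-5-methylbenzaldehyde oxime | COc1c(OCc2ccccc2)c(C)c(O[Si](C)(C)C(C)(C)C)c(/C=N/O)c1OCc1ccccc1 | intermediate
14 | (Z)-2,4-bis(benzyloxy)-6-[(tert-butyldimethylsilyl)oxy]-N-hydroxy-3-methoxy-5-methylbenzenecarboximidoyl chloride | COc1c(OCc2ccccc2)c(C)c(O[Si](C)(C)C(C)(C)C)c(/C(Cl)=N/O)c1OCc1ccccc1 | intermediate
15 | 2,4-bis(benzyloxy)-6-[(tert-butyldimethylsilyl)oxy]-3-methoxy-5-methylbenzonitrile oxide | COc1c(OCc2ccccc2)c(C)c(O[Si](C)(C)C(C)(C)C)c(C#[N+][O-])c1OCc1ccccc1 | intermediate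
16 | 4-(benzyloxy)benzaldehyde | O=Cc1ccc(OCc2ccccc2)cc1 | starting material
17 | ethynyltrimethylsilane | C#C[Si](C)(C)C | starting material
18 | (R)-1-[4-(benzyloxy)phenyl]-3-(trimethylsilyl)prop-2-yn-1-ol | C[Si](C)(C)C#C[C@H](O)c1ccc(OCc2ccccc2)cc1 | intermediate
19 | (S)-1-[4-(benzyloxy)phenyl]prop-2-yn-1-ol | C#C[C@H](O)c1ccc(OCc2ccccc2)cc1 | intermediate
20 | tert-butyl({(1S)-1-[4-(benzyloxy)phenyl]prop-2-yn-1-yl}oxy)dimethylsilane | C#C[C@H](O[Si](C)(C)C(C)(C)C)c1ccc(OCc2ccccc2)cc1 | intermediate
21 | chlorobis(cyclopentadienyl){(1E,3S)-3-[4-(benzyloxy)phenyl]-3-[(tert-butyldimethylsilyl)oxy]prop-1-en-1-yl}zirconium (cyclopentadienyl rings written σ-bonded) | Cl[Zr](/C=C/[C@H](O[Si](C)(C)C(C)(C)C)c1ccc(OCc2ccccc2)cc1)(C1C=CC=C1)C1C=CC=C1 | intermediate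
22 | tert-butyl({(1S,2E)-1-[4-(benzyloxy)phenyl]-3-iodoprop-2-en-1-yl}oxy)dimethylsilane | I/C=C/[C@H](O[Si](C)(C)C(C)(C)C)c1ccc(OCc2ccccc2)cc1 | intermediate
23 | tert-butyl({(1S,2E)-1-[4-(benzyloxy)phenyl]-3-methoxyprop-2-en-1-yl}oxy)dimethylsilane | CO/C=C/[C@H](O[Si](C)(C)C(C)(C)C)c1ccc(OCc2ccccc2)cc1 | intermediate
24 | (4R,5S)-3-{2,4-bis(benzyloxy)-6-[(tert-butyldimethylsilyl)oxy]-3-methoxy-5-methylphenyl}-4-{(S)-[4-(benzyloxy)phenyl][(tert-butyldimethylsilyl)oxy]methyl}-5-methoxy-4,5-dihydro-1,2-oxazole | COc1c(OCc2ccccc2)c(C)c(O[Si](C)(C)C(C)(C)C)c(C2=NO[C@H](OC)[C@H]2[C@H](O[Si](C)(C)C(C)(C)C)c2ccc(OCc3ccccc3)cc2)c1OCc1ccccc1 | intermediate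
25 | 3,5-bis(benzyloxy)-2-[(4R,5S)-4-{(S)-[4-(benzyloxy)phenyl][(tert-butyldimethylsilyl)oxy]methyl}-5-methoxy-4,5-dihydro-1,2-oxazol-3-yl]-4-methoxy-6-methylphenol | COc1c(OCc2ccccc2)c(C)c(O)c(C2=NO[C@H](OC)[C@H]2[C@H](O[Si](C)(C)C(C)(C)C)c2ccc(OCc3ccccc3)cc2)c1OCc1ccccc1 | intermediate
26 | ring-opened N–H ketimine methyl hemiacetal of 25: 3-aryl-3-imino-1-methoxy-2-[(S)-aryl(silyloxy)methyl]propan-1-ol, all three stereocentres as in 25 | COc1c(OCc2ccccc2)c(C)c(O)c(C(=N)[C@@H]([C@H](O)OC)[C@H](O[Si](C)(C)C(C)(C)C)c2ccc(OCc3ccccc3)cc2)c1OCc1ccccc1 | intermediate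
27 | (2S,3R)-5,7-bis(benzyloxy)-3-{(S)-[4-(benzyloxy)phenyl][(tert-butyldimethylsilyl)oxy]methyl}-2-hydroxy-6-methoxy-8-methylchroman-4-one | COc1c(OCc2ccccc2)c(C)c2c(c1OCc1ccccc1)C(=O)[C@H]([C@H](O[Si](C)(C)C(C)(C)C)c1ccc(OCc3ccccc3)cc1)[C@@H](O)O2 | intermediate
28 | (2S,3R)-3-{(S)-[(tert-butyldimethylsilyl)oxy](4-hydroxyphenyl)methyl}-2,5,7-trihydroxy-6-methoxy-8-methylchroman-4-one | COc1c(O)c(C)c2c(c1O)C(=O)[C@H]([C@H](O[Si](C)(C)C(C)(C)C)c1ccc(O)cc1)[C@@H](O)O2 | intermediate
29 | (2S,3R)-2,5,7-trihydroxy-3-[(S)-hydroxy(4-hydroxyphenyl)methyl]-6-methoxy-8-methylchroman-4-one | COc1c(O)c(C)c2c(c1O)C(=O)[C@H]([C@H](O)c1ccc(O)cc1)[C@@H](O)O2 | target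

## Step count and risk

Total: 17 steps (steps 1–8 to dipole 15, steps 9–12 to enol ether 23, step 13, steps 14–17 to 29). Longest linear sequence: 13 steps (1–8 and 13–17) from 1.

Least certain steps:

Step 13 (key step). The dipole carbon is screened by two ortho ether groups and the enol ether is 1,2-disubstituted with a bulky allylic carbon. The cycloaddition may therefore be slow enough for thermal isomerisation of the dipole to the isocyanate to compete, and the longer heating may lower the facial discrimination between an inside and an outside silyloxy group. The fallback uses a smaller, hydrogen-bonded dipole made in the flask. It sets out from 11, which is condensed with NH2OH·HCl/NaOAc to 2,4-bis(benzyloxy)-6-hydroxy-3-methoxy-5-methylbenzaldehyde oxime F1. F1 is chlorinated with NCS in DMF at 0 °C to the hydroximoyl chloride (Z)-2,4-bis(benzyloxy)-N,6-dihydroxy-3-methoxy-5-methylbenzenecarboximidoyl chloride F2. F2 is warmed with 23 and solid KHCO3 in EtOAc, so that 2,4-bis(benzyloxy)-6-hydroxy-3-methoxy-5-methylbenzonitrile oxide F3 forms slowly and adds as it forms. This comes back to the route at 25 and makes steps 6 and 14 unnecessary.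

Step 15. Tautomerisation of the N–H imine to the enamine before hydrolysis would epimerise C3. Prolonged heating may also cause loss of methanol across C4–C5 of the isoxazoline or loss of water from the lactol towards a chromone. The fallback joins ring opening and debenzylation in one hydrogenolysis at room temperature. It sets out from 25, which is stirred under H2 (1 atm) with Pd(OH)2/C and B(OH)3 in THF/MeOH/H2O. The N–O bond and the three benzyl ethers are cleaved together, boric acid hydrolyses the imine, and the sequence comes back to the route at 28. No compound outside the list is formed (F0).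

Step 17. With the para-hydroxyl free, the weakly acidic fluoride medium may ionise the C9–O bond (epimerisation through a quinone methide) or dehydrate the lactol. The fallback inverts the order of the two deprotections. It sets out from 27, which is desilylated with HF·pyridine/pyridine while the phenols are still benzylated, giving (2S,3R)-5,7-bis(benzyloxy)-3-{(S)-[4-(benzyloxy)phenyl](hydroxy)methyl}-2-hydroxy-6-methoxy-8-methylchroman-4-one F4. Monitored hydrogenolysis (H2, Pd/C, EtOAc, rt) then comes back to the route at 29.

Step 9. Incomplete enantiofacial control in the alkynylation would lower the enantiomeric purity at C9, which no later step corrects. The fallback replaces catalyst control by enzymatic resolution. It sets out from 16, which is treated with HC≡CMgBr in THF to give racemic 1-[4-(benzyloxy)phenyl]prop-2-yn-1-ol F5. Candida antarctica lipase B with vinyl acetate is expected to acylate the R antipode to (R)-1-[4-(benzyloxy)phenyl]prop-2-yn-1-yl acetate F6 and leave the S alcohol, which comes back to the route at 19.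

Step 5. n-BuLi may also deprotonate a benzylic CH2 of the benzyl ethers (followed by a 1,2-shift) or the aryl methyl group. The fallback replaces deprotonation by halogen–metal exchange. It sets out from 8, which is brominated at its only free ring position with NBS in MeCN at 0 °C to 1,3-bis(benzyloxy)-4-bromo-2-methoxy-5-(methoxymethoxy)-6-methylbenzene F7. Exchange with n-BuLi at −78 °C is faster than any deprotonation and comes back to the route at 9.

## Further compounds

F1 | step 13 | 2,4-bis(benzyloxy)-6-hydroxy-3-methoxy-5-methylbenzaldehyde oxime | COc1c(OCc2ccccc2)c(C)c(O)c(/C=N/O)c1OCc1ccccc1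
F2 | step 13 | (Z)-2,4-bis(benzyloxy)-N,6-dihydroxy-3-methoxy-5-methylbenzenecarboximidoyl chloride | COc1c(OCc2ccccc2)c(C)c(O)c(/C(Cl)=N/O)c1OCc1ccccc1
F3 | step 13 | 2,4-bis(benzyloxy)-6-hydroxy-3-methoxy-5-methylbenzonitrile oxide | COc1c(OCc2ccccc2)c(C)c(O)c(C#[N+][O-])c1OCc1ccccc1
F0 | step 15 | none | none
F4 | step 17 | (2S,3R)-5,7-bis(benzyloxy)-3-{(S)-[4-(benzyloxy)phenyl](hydroxy)methyl}-2-hydroxy-6-methoxy-8-methylchroman-4-one | COc1c(OCc2ccccc2)c(C)c2c(c1OCc1ccccc1)C(=O)[C@H]([C@H](O)c1ccc(OCc3ccccc3)cc1)[C@@H](O)O2
F5 | step 9 | racemic 1-[4-(benzyloxy)phenyl]prop-2-yn-1-ol | C#CC(O)c1ccc(OCc2ccccc2)cc1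
F6 | step 9 | (R)-1-[4-(benzyloxy)phenyl]prop-2-yn-1-yl acetate | CC(=O)O[C@H](C#C)c1ccc(OCc2ccccc2)cc1
F7 | step 5 | 1,3-bis(benzyloxy)-4-bromo-2-methoxy-5-(methoxymethoxy)-6-methylbenzene | COCOc1c(C)c(OCc2ccccc2)c(OC)c(OCc2ccccc2)c1Br
A1 | alternative 1 | 3,5-diisopropoxy-4-methoxy-2-methylphenol | COc1c(OC(C)C)c(C)c(O)cc1OC(C)C
A2 | alternative 1 | 3-isopropoxy-4-(1-isopropoxyvinyl)-4-methoxy-2-methylcyclobut-2-en-1-one (racemic) | CC1=C(OC(C)C)C(OC)(C(=C)OC(C)C)C1=O
A3 | alternative 2 | (2R,3S)-1-[2,4-bis(benzyloxy)-6-hydroxy-3-methoxy-5-methylphenyl]-3-[4-(benzyloxy)phenyl]-2-(1,3-dioxolan-2-yl)-3-[(triisopropylsilyl)oxy]propan-1-one | COc1c(OCc2ccccc2)c(C)c(O)c(c1OCc1ccccc1)C(=O)[C@H]([C@H](O[Si](C(C)C)(C(C)C)C(C)C)c1ccc(OCc2ccccc2)cc1)C1OCCO1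
A4 | alternative 2 | (2R,3S)-3-[4-(benzyloxy)phenyl]-2-(1,3-dioxolan-2-yl)-3-[(triisopropylsilyl)oxy]propanoic acid | OC(=O)[C@H]([C@H](O[Si](C(C)C)(C(C)C)C(C)C)c1ccc(OCc2ccccc2)cc1)C1OCCO1
A5 | alternative 2 | 3,5-bis(benzyloxy)-4-methoxy-2-methyl-6-(trimethylsilyl)phenyl trifluoromethanesulfonate | COc1c(OCc2ccccc2)c(C)c(OS(=O)(=O)C(F)(F)F)c([Si](C)(C)C)c1OCc1ccccc1
A6 | alternative 3 | (2S,3R)-5,7-bis(benzyloxy)-3-{(S)-[4-(benzyloxy)phenyl][(tert-butyldimethylsilyl)oxy]methyl}-2-hydroxy-6-methoxy-8-methylchroman-4-one | COc1c(OCc2ccccc2)c(C)c2c(c1OCc1ccccc1)C(=O)[C@H]([C@H](O[Si](C)(C)C(C)(C)C)c1ccc(OCc3ccccc3)cc1)[C@@H](O)O2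
A7 | alternative 3 | 3,5-bis(benzyloxy)-2-{(3S)-3-[4-(benzyloxy)phenyl]-3-[(tert-butyldimethylsilyl)oxy]propanoyl}-4-methoxy-6-methylphenyl formate | COc1c(OCc2ccccc2)c(C)c(OC=O)c(C(=O)C[C@H](O[Si](C)(C)C(C)(C)C)c2ccc(OCc3ccccc3)cc2)c1OCc1ccccc1
A8 | alternative 3 | 4,6-bis(benzyloxy)-3-{(2S)-2-[4-(benzyloxy)phenyl]-2-[(tert-butyldimethylsilyl)oxy]ethyl}-5-methoxy-7-methyl-1-benzofuran | COc1c(OCc2ccccc2)c(C)c2occ(C[C@H](O[Si](C)(C)C(C)(C)C)c3ccc(OCc4ccccc4)cc3)c2c1OCc1ccccc1
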